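The trans-decalin (C1–C10; ring 1 = C5–C6–C7–C8–C9–C10 with the C8 methylene and the C9 arylmethyl group, ring 2 = C1–C2–C3–C4–C5–C10 with C3–Br and quaternary C4) is cut at the ring-fusion bond C5–C10. C10 is γ to C3, so with C3 as a ketone C1/C10 become an α-branched aldehyde and C5 the β-carbon of an enone. One amine-catalysed operation on an acyclic keto aldehyde then forms C5–C10 by intramolecular Michael addition (ring 1; C10 and C5 set from the existing C9 centre) and closes ring 2 by aldol condensation, leaving an enone whose only enolisable position is C4.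

Key step: step 14

Remark: the decalin numbers above are also used for the acyclic precursors. Ar = 3-bromo-2-[(tert-butyldimethylsilyl)oxy]-5-(methoxycarbonyl)phenyl. Lactone 7 is used as the racemate because its stereocentre (the future C10) is erased and re-set in step 14, so 13, 15, 16, 18–20, 22 and 23 are epimer mixtures at that carbon only.

Step 1
Reactants: 1 methyl 4-hydroxy-3-methylbenzoate
Product: 2 methyl 3-bromo-4-hydroxy-5-methylbenzoate
Conditions: Br2, AcOH, 25 °C
Reagents that add atoms: bromine, BrBr
Why: Electrophilic aromatic bromination should go to the only free position ortho to the phenol, the para position being blocked by the ester.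

Step 2
Reactants: 2 methyl 3-bromo-4-hydroxy-5-methylbenzoate
Product: 3 methyl 3-bromo-4-[(tert-butyldimethylsilyl)oxy]-5-methylbenzoate
Conditions: TBSCl, imidazole, DMF, 25 °C
Reagents that add atoms: tert-butyldimethylsilyl chloride, CC(C)(C)[Si](C)(C)Cl
Why: Standard phenol silylation masks the acidic OH for the radical, enolate and organometallic steps, and an aryl silyl ether resists dilute acid but is cleaved by hydroxide at the end.

Step 3
Reactants: 3 methyl 3-bromo-4-[(tert-butyldimethylsilyl)oxy]-5-methylbenzoate
Product: 4 methyl 3-bromo-5-(bromomethyl)-4-[(tert-butyldimethylsilyl)oxy]benzoate (ArCH2Br)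
Conditions: NBS, AIBN (cat.), PhCF3, 85 °C
Reagents that add atoms: N-bromosuccinimide, O=C1CCC(=O)N1Br
Why: Wohl–Ziegler radical bromination should functionalise the single benzylic methyl group of the electron-poor ring.

Step 4
Reactants: 5 5-bromo-2-methylpent-2-ene
Product: 6 5-iodo-2-methylpent-2-ene
Conditions: NaI, acetone, reflux
Reagents that add atoms: sodium iodide, [Na+].[I-]
Why: Finkelstein exchange at the unhindered primary carbon gives the more reactive alkylating agent needed for step 15.

Step 5
Reactants: 7 (±)-4-methyloxolan-2-one (β-methyl-γ-butyrolactone)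
Product: 10 4-[(tert-butyldimethylsilyl)oxy]-3-methylbutanoic acid (racemic), via potassium 4-hydroxy-3-methylbutanoate 8 (not isolated), via silyl ester silyl ether 9 (not isolated)
Conditions: KOH, MeOH/H2O, 25 °C, evaporate; TBSCl, imidazole, DMF, 25 °C; then K2CO3 (cat.), MeOH/THF/H2O, 25 °C
Reagents that add atoms: potassium hydroxide, [K+].[OH-]; tert-butyldimethylsilyl chloride, CC(C)(C)[Si](C)(C)Cl
Why: Saponification opens the lactone, exhaustive silylation prevents relactonisation, and the labile silyl ester is then solvolysed selectively beside the silyl ether.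

Step 6
Reactants: 10 4-[(tert-butyldimethylsilyl)oxy]-3-methylbutanoic acid; 11 (S)-4-benzyloxazolidin-2-one
Product: 13 (4S)-4-benzyl-3-{4-[(tert-butyldimethylsilyl)oxy]-3-methylbutanoyl}oxazolidin-2-one (epimer mixture at the methyl-bearing carbon), via mixed pivalic anhydride 12 (not isolated)
Conditions: PivCl, Et3N, THF, –20 °C; then 11, LiCl, 25 °C
Reagents that add atoms: none
Why: N-Acylation of the Evans auxiliary through the mixed pivalic anhydride is the standard entry to the imide, the oxazolidinone attacking the less hindered acyl group.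

Step 7
Reactants: 13 (4S)-4-benzyl-3-{4-[(tert-butyldimethylsilyl)oxy]-3-methylbutanoyl}oxazolidin-2-one; 4 ArCH2Br
Product: 15 (4S)-4-benzyl-3-{(2S)-2-(ArCH2)-4-[(tert-butyldimethylsilyl)oxy]-3-methylbutanoyl}oxazolidin-2-one, via sodium enolate 14 (not isolated)
Conditions: NaN(SiMe3)2, THF, –78 °C; then 4, –78 → –40 °C
Reagents that add atoms: none
Why: In this Evans asymmetric alkylation the chelated (Z)-sodium enolate should be benzylated on the face opposite the benzyl group of the auxiliary, which sets the arylmethyl carbon (future C9) as (S).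

Step 8
Reactants: 15 (4S)-4-benzyl-3-{(2S)-2-(ArCH2)-4-[(tert-butyldimethylsilyl)oxy]-3-methylbutanoyl}oxazolidin-2-one
Product: 16 S-ethyl (2S)-2-(ArCH2)-4-[(tert-butyldimethylsilyl)oxy]-3-methylbutanethioate
Conditions: EtSH, n-BuLi, THF, 0 °C
Reagents that add atoms: ethanethiol, CCS
Why: Thiolate cleaves hindered N-acyloxazolidinones at the exocyclic carbonyl (transthioesterification), which should release the auxiliary without touching the α-stereocentre, the methyl benzoate or the silyl ethers.

Step 9
Reactants: 16 S-ethyl (2S)-2-(ArCH2)-4-[(tert-butyldimethylsilyl)oxy]-3-methylbutanethioate; 17 [2-(1,3-dioxolan-2-yl)ethyl]zinc bromide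
Product: 18 (4S)-4-(ArCH2)-6-[(tert-butyldimethylsilyl)oxy]-1-(1,3-dioxolan-2-yl)-5-methylhexan-3-one (C8 ketone)
Conditions: PdCl2(PPh3)2 (5 mol%), toluene/THF, 25 °C
Reagents that add atoms: none
Why: Fukuyama coupling should give the ketone without over-addition or epimerisation and tolerates the methyl ester, the acyl–sulfur bond reacting with zerovalent palladium at 25 °C before the hindered, electron-rich aryl bromide.

Step 10
Reactants: 18 (4S)-4-(ArCH2)-6-[(tert-butyldimethylsilyl)oxy]-1-(1,3-dioxolan-2-yl)-5-methylhexan-3-one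
Product: 19 tertiary β-hydroxysilane, the adduct of Me3SiCH2 to the C8 ketone of 18 (mixture at the new carbinol carbon)
Conditions: Me3SiCH2MgCl, CeCl3, THF, –78 → 0 °C
Reagents that add atoms: (trimethylsilyl)methylmagnesium chloride, C[Si](C)(C)C[Mg]Cl
Why: The weakly basic organocerium reagent adds to the enolisable α-branched ketone without deprotonating it (first half of a Peterson olefination), so the C9 configuration should survive, and the ketone reacts far faster than the aryl ester.

Step 11
Reactants: 19 tertiary β-hydroxysilane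
Product: 20 (5S)-5-(ArCH2)-7-hydroxy-6-methyl-4-methylideneheptanal
Conditions: HCl (1 M aq.), THF, 25 °C
Reagents that add atoms: water, O
Why: Acid completes the Peterson olefination by anti-elimination to the 1,1-disubstituted alkene (the C8 methylene) and also hydrolyses the dioxolane and the primary alkyl silyl ether, whereas the aryl silyl ether and the methyl ester are stable to dilute acid.

Step 12
Reactants: 20 (5S)-5-(ArCH2)-7-hydroxy-6-methyl-4-methylideneheptanal; 21 3-(triphenylphosphoranylidene)butan-2-one
Product: 22 (3E,8S)-8-(ArCH2)-10-hydroxy-3,9-dimethyl-7-methylidenedec-3-en-2-one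
Conditions: toluene, 80 °C
Reagents that add atoms: none
Why: Wittig olefination with the stabilised α-methyl ylide should give the (E)-trisubstituted enone and tolerates the free alcohol.

Step 13
Reactants: 22 (3E,8S)-8-(ArCH2)-10-hydroxy-3,9-dimethyl-7-methylidenedec-3-en-2-one
Product: 23 (3S,7E)-3-(ArCH2)-2,8-dimethyl-4-methylidene-9-oxodec-7-enal
Conditions: Dess–Martin periodinane, CH2Cl2, 25 °C
Reagents that add atoms: none
Why: Dess–Martin oxidation should convert the primary alcohol into the α-branched aldehyde under neutral conditions that leave the enone and both alkenes untouched.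

Step 14
Reactants: 23 (3S,7E)-3-(ArCH2)-2,8-dimethyl-4-methylidene-9-oxodec-7-enal
Product: 25 trans-fused 9-(ArCH2)-4,10-dimethyl-8-methylidene-decal-1-en-3-one (C5–H trans and C9–CH2Ar cis to the C10 methyl; C4 methyl equatorial, epimerisable), via Michael adduct keto aldehyde 24 (not isolated)
Conditions: pyrrolidine (30 mol%), PhCO2H (30 mol%), toluene, 25 → 60 °C
Reagents that add atoms: none
Why: Pyrrolidine converts the aldehyde of 23 into its enamine (C1=C10), whose carbon C10 adds 6-exo-trig to C5, the β-carbon of the (E)-α-methyl enone, forming the C5–C10 bond, ring 1 and the quaternary centre (keto aldehyde 24); the methyl ketone carbon C2 then condenses, again under amine catalysis, with the now non-enolisable aldehyde C1 (6-enolendo-exo-trig aldol, loss of water) and closes ring 2 as the cyclohexenone. The closest known reaction type is the enamine-mediated Robinson-type (Michael/aldol) annulation of α,α-disubstituted aldehydes with vinyl ketones (Yamada–Otani condensation), here with the Michael step made intramolecular as in amine-catalysed cyclisations of formyl enones. Ring 1 should close through a chair in which both reacting exocyclic π-bonds (C10=C1 and C5=C4) are equatorial, so the C10 methyl and the C5 hydrogen end up axial and trans, which is the trans ring fusion. The configuration at C10 is controlled by the C9 stereocentre, whose arylmethyl group stays equatorial while its C–H eclipses the enamine double bond (allylic 1,3-strain), leaving one enamine face open; both C10 epimers of 23 converge because the enamine erases that centre, and C4 of 25 is epimerisable and is erased in step 15. The step needs enamine formation at the aldehyde in preference to the conjugated methyl ketone and Michael addition before aldol closure, which the higher carbonyl reactivity of the aldehyde and ring size (a direct aldol would need a ten-membered ring) secure.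

Step 15
Reactants: 25 trans-fused 9-(ArCH2)-4,10-dimethyl-8-methylidene-decal-1-en-3-one; 6 5-iodo-2-methylpent-2-ene
Product: 27 the C4-alkylated enone (C4 methyl axial and cis to the C10 methyl, 4-methylpent-3-enyl equatorial), via lithium enolate 26 (not isolated)
Conditions: LiN(iPr)2, THF, –78 °C; then 6, DMPU, –78 → –20 °C
Reagents that add atoms: none
Why: Kinetic α′-deprotonation of the cyclohexenone can only occur at C4 (the γ-carbon C10 is quaternary), and the cross-conjugated enolate should be alkylated on the face opposite the axial C10 methyl, which places the new chain equatorial and the C4 methyl axial.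

Step 16
Reactants: 27 the C4-alkylated enone
Product: 28 the saturated C3 ketone (1,2-dihydro-27)
Conditions: [(Ph3P)CuH]6 (5 mol%), PhMe2SiH, t-BuOH, toluene, 25 °C
Reagents that add atoms: none
Why: Copper hydride-catalysed conjugate reduction (Stryker-type) should reduce only the enone C1=C2 bond and leave the isolated alkenes, the aryl bromide and the ester.

Step 17
Reactants: 28 the saturated C3 ketone
Product: 29 the axial C3 alcohol (OH trans to the C4 and C10 methyl groups)
Conditions: LiBH(s-Bu)3, THF, –78 °C
Reagents that add atoms: none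
Why: The bulky hydride should attack the C3 ketone along the equatorial trajectory, as with other 4,4-disubstituted 3-oxodecalins, giving the axial alcohol needed for inversion.

Step 18
Reactants: 29 the axial C3 alcohol
Product: 30 methyl ester and aryl silyl ether of the target (C3–Br equatorial, cis to the C4 and C10 methyl groups)
Conditions: CBr4, PPh3, toluene, 0 → 60 °C
Reagents that add atoms: tetrabromomethane, BrC(Br)(Br)Br
Why: Appel bromination displaces the axial oxyphosphonium group by SN2, so inversion should deliver the equatorial bromide at C3.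

Step 19
Reactants: 30 methyl ester and aryl silyl ether of the target
Product: 31 callophycoic acid H
Conditions: LiOH, THF/MeOH/H2O, 40 °C; then HCl (1 M aq.) to pH 3
Reagents that add atoms: lithium hydroxide, [Li+].[OH-]
Why: Hydroxide saponifies the methyl ester and cleaves the electron-poor aryl silyl ether in one operation, while the equatorial neopentylic bromide has neither an accessible backside nor an antiperiplanar hydrogen and should survive.

Compound list
1 | methyl 4-hydroxy-3-methylbenzoate | COC(=O)c1ccc(O)c(C)c1 | starting material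
2 | methyl 3-bromo-4-hydroxy-5-methylbenzoate | COC(=O)c1cc(C)c(O)c(Br)c1 | intermediate
3 | methyl 3-bromo-4-[(tert-butyldimethylsilyl)oxy]-5-methylbenzoate | COC(=O)c1cc(C)c(O[Si](C)(C)C(C)(C)C)c(Br)c1 | intermediate
4 | methyl 3-bromo-5-(bromomethyl)-4-[(tert-butyldimethylsilyl)oxy]benzoate (ArCH2Br) | COC(=O)c1cc(CBr)c(O[Si](C)(C)C(C)(C)C)c(Br)c1 | intermediate
5 | 5-bromo-2-methylpent-2-ene | CC(C)=CCCBr | starting material
6 | 5-iodo-2-methylpent-2-ene | CC(C)=CCCI | intermediate
7 | (±)-4-methyloxolan-2-one | CC1COC(=O)C1 | starting material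
8 | potassium 4-hydroxy-3-methylbutanoate (not isolated) | CC(CO)CC(=O)[O-].[K+] | intermediate
9 | tert-butyldimethylsilyl 4-[(tert-butyldimethylsilyl)oxy]-3-methylbutanoate (not isolated) | CC(CO[Si](C)(C)C(C)(C)C)CC(=O)O[Si](C)(C)C(C)(C)C | intermediate
10 | 4-[(tert-butyldimethylsilyl)oxy]-3-methylbutanoic acid (racemic) | CC(CO[Si](C)(C)C(C)(C)C)CC(=O)O | intermediate
11 | (S)-4-benzyloxazolidin-2-one | O=C1N[C@@H](Cc2ccccc2)CO1 | starting material
12 | 4-[(tert-butyldimethylsilyl)oxy]-3-methylbutanoic pivalic anhydride (not isolated) | CC(CO[Si](C)(C)C(C)(C)C)CC(=O)OC(=O)C(C)(C)C | intermediate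
13 | (4S)-4-benzyl-3-{4-[(tert-butyldimethylsilyl)oxy]-3-methylbutanoyl}oxazolidin-2-one | CC(CO[Si](C)(C)C(C)(C)C)CC(=O)N1[C@@H](Cc2ccccc2)COC1=O | intermediate
14 | sodium (Z)-enolate of 13 (not isolated) | CC(CO[Si](C)(C)C(C)(C)C)/C=C(\[O-])N1[C@@H](Cc2ccccc2)COC1=O.[Na+] | intermediate
15 | (4S)-4-benzyl-3-{(2S)-2-(ArCH2)-4-[(tert-butyldimethylsilyl)oxy]-3-methylbutanoyl}oxazolidin-2-one | CC(CO[Si](C)(C)C(C)(C)C)[C@H](Cc1cc(C(=O)OC)cc(Br)c1O[Si](C)(C)C(C)(C)C)C(=O)N1[C@@H](Cc2ccccc2)COC1=O | intermediate
16 | S-ethyl (2S)-2-(ArCH2)-4-[(tert-butyldimethylsilyl)oxy]-3-methylbutanethioate | CC(CO[Si](C)(C)C(C)(C)C)[C@H](Cc1cc(C(=O)OC)cc(Br)c1O[Si](C)(C)C(C)(C)C)C(=O)SCC | intermediate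
17 | [2-(1,3-dioxolan-2-yl)ethyl]zinc bromide | Br[Zn]CCC1OCCO1 | starting material
18 | (4S)-4-(ArCH2)-6-[(tert-butyldimethylsilyl)oxy]-1-(1,3-dioxolan-2-yl)-5-methylhexan-3-one | CC(CO[Si](C)(C)C(C)(C)C)[C@H](Cc1cc(C(=O)OC)cc(Br)c1O[Si](C)(C)C(C)(C)C)C(=O)CCC1OCCO1 | intermediate
19 | tertiary β-hydroxysilane from 18 (C9 as in 18; carbinol carbon unassigned) | CC(CO[Si](C)(C)C(C)(C)C)[C@H](Cc1cc(C(=O)OC)cc(Br)c1O[Si](C)(C)C(C)(C)C)C(O)(C[Si](C)(C)C)CCC1OCCO1 | intermediate
20 | (5S)-5-(ArCH2)-7-hydroxy-6-methyl-4-methylideneheptanal | OCC(C)[C@H](Cc1cc(C(=O)OC)cc(Br)c1O[Si](C)(C)C(C)(C)C)C(=C)CCC=O | intermediate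
21 | 3-(triphenylphosphoranylidene)butan-2-one | CC(=O)C(C)=P(c1ccccc1)(c1ccccc1)c1ccccc1 | starting material
22 | (3E,8S)-8-(ArCH2)-10-hydroxy-3,9-dimethyl-7-methylidenedec-3-en-2-one | OCC(C)[C@H](Cc1cc(C(=O)OC)cc(Br)c1O[Si](C)(C)C(C)(C)C)C(=C)CC/C=C(\C)C(C)=O | intermediate
23 | (3S,7E)-3-(ArCH2)-2,8-dimethyl-4-methylidene-9-oxodec-7-enal | O=CC(C)[C@H](Cc1cc(C(=O)OC)cc(Br)c1O[Si](C)(C)C(C)(C)C)C(=C)CC/C=C(\C)C(C)=O | intermediate
24 | Michael adduct: ring 1 cyclohexane with C10 (CH3, CHO), C5 (3-oxobutan-2-yl), C8 methylidene, C9 CH2Ar (not isolated) | C=C1CC[C@H](C(C)C(C)=O)[C@@](C)(C=O)[C@@H]1Cc1cc(C(=O)OC)cc(Br)c1O[Si](C)(C)C(C)(C)C | intermediate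
25 | trans-fused 9-(ArCH2)-4,10-dimethyl-8-methylidene-decal-1-en-3-one (C4 methyl equatorial) | C=C1CC[C@@H]2[C@@H](C)C(=O)C=C[C@@]2(C)[C@@H]1Cc1cc(C(=O)OC)cc(Br)c1O[Si](C)(C)C(C)(C)C | intermediate
26 | lithium cross-conjugated enolate of 25 (not isolated) | C=C1CC[C@@H]2C(C)=C([O-])C=C[C@@]2(C)[C@@H]1Cc1cc(C(=O)OC)cc(Br)c1O[Si](C)(C)C(C)(C)C.[Li+] | intermediate
27 | C4-alkylated enone (C4: axial CH3, equatorial 4-methylpent-3-enyl) | C=C1CC[C@@H]2[C@@](C)(CCC=C(C)C)C(=O)C=C[C@@]2(C)[C@@H]1Cc1cc(C(=O)OC)cc(Br)c1O[Si](C)(C)C(C)(C)C | intermediate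
28 | saturated C3 ketone | C=C1CC[C@@H]2[C@@](C)(CCC=C(C)C)C(=O)CC[C@@]2(C)[C@@H]1Cc1cc(C(=O)OC)cc(Br)c1O[Si](C)(C)C(C)(C)C | intermediate
29 | axial C3 alcohol | C=C1CC[C@@H]2[C@@](C)(CCC=C(C)C)[C@@H](O)CC[C@@]2(C)[C@@H]1Cc1cc(C(=O)OC)cc(Br)c1O[Si](C)(C)C(C)(C)C | intermediate
30 | methyl ester and aryl silyl ether of the target (equatorial C3 bromide) | C=C1CC[C@@H]2[C@@](C)(CCC=C(C)C)[C@H](Br)CC[C@@]2(C)[C@@H]1Cc1cc(C(=O)OC)cc(Br)c1O[Si](C)(C)C(C)(C)C | intermediate
31 | callophycoic acid H | C=C1CC[C@@H]2[C@@](C)(CCC=C(C)C)[C@H](Br)CC[C@@]2(C)[C@@H]1Cc1cc(C(=O)O)cc(Br)c1O | target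

Total step count: 19. Longest linear sequence: 16 steps (steps 1–3, then 7–19).

Steps most likely to fail:

Step 14. Enamine formation at the hindered α-branched aldehyde may be slower than dienamine formation at the methyl ketone, and a reversible Michael addition could erode facial control or stall before dehydration. The fallback uses a different activation mode and sets out from 23. The aldehyde alone is silylated (Me3SiCl, Et3N, DMF, 25 °C) to the trimethylsilyl enol ether F1. TiCl4 in CH2Cl2 at –78 °C then activates the enone for an intramolecular Mukaiyama–Michael addition that forms the same C5–C10 bond and, after aqueous work-up, gives keto aldehyde 24 as an isolated compound. KOH in MeOH effects the aldol condensation, and the route is rejoined at 25.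

Step 18. On the neopentylic axial oxyphosphonium intermediate, E2 elimination towards C2 and a Wagner–Meerwein shift of the antiperiplanar C4 methyl may outrun backside attack by bromide. The fallback avoids backside attack and sets out from ketone 28. NaBH4 (MeOH, 0 °C) delivers hydride axially and should give the equatorial C3 alcohol F2. SOBr2 in dioxane then replaces OH by Br with retention through the bromosulfite (internal substitution), and the route is rejoined at 30.

Step 15. C-Alkylation of the fully substituted, hindered enolate by an unactivated homoallylic iodide may be slow, so that E2 elimination of the iodide, O-alkylation or proton transfer compete. The fallback builds the chain in two C–C bond formations and sets out from 25. LiN(iPr)2 followed by Me3SiCl gives the trimethylsilyl dienol ether F3. A BF3·OEt2-promoted Mukaiyama–Michael addition to acrolein (CH2Cl2, –78 °C) should deliver the 3-oxopropyl group to C4 from the same face, giving the enone aldehyde F4. A Wittig reaction with isopropylidenetriphenylphosphorane (from isopropyltriphenylphosphonium iodide and n-BuLi) completes the 4-methylpent-3-enyl chain and rejoins the route at 27.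

Further compounds
F1 | step 14 | trimethylsilyl enol ether of aldehyde 23 | C[Si](C)(C)OC=C(C)[C@H](Cc1cc(C(=O)OC)cc(Br)c1O[Si](C)(C)C(C)(C)C)C(=C)CC/C=C(\C)C(C)=O
F2 | step 18 | equatorial C3 alcohol (C3 epimer of 29) | C=C1CC[C@@H]2[C@@](C)(CCC=C(C)C)[C@H](O)CC[C@@]2(C)[C@@H]1Cc1cc(C(=O)OC)cc(Br)c1O[Si](C)(C)C(C)(C)C
F3 | step 15 | trimethylsilyl dienol ether of enone 25 | C=C1CC[C@@H]2C(C)=C(O[Si](C)(C)C)C=C[C@@]2(C)[C@@H]1Cc1cc(C(=O)OC)cc(Br)c1O[Si](C)(C)C(C)(C)C
F4 | step 15 | C4-(3-oxopropyl) enone aldehyde | C=C1CC[C@@H]2[C@@](C)(CCC=O)C(=O)C=C[C@@]2(C)[C@@H]1Cc1cc(C(=O)OC)cc(Br)c1O[Si](C)(C)C(C)(C)C
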